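**Retrosynthetic overview**
1. The target is guibourtinidol-(4α→6)-fisetinidol. The last disconnections are six O-benzyl groups (one hydrogenolysis) and the upper C3–OH, traced back to a C3–B(pin) bond (stereoretentive oxidation).
2. The upper ring C is cut twice, at O1–C2 and C3–C4: an oxa-[4+2] cycloaddition of an ortho-quinone methide (O1=C8a–C4a=C4, drawn from the upper ring A) with an (E)-β-boryl-4-benzyloxystyrene (C2=C3). This joins the two halves and sets C2, C3 and C4 together.
3. Enabling feature: in the upper unit the phenolic O1 on C8a is ortho to the doubly benzylic C4, so O1–C8a–C4a–C4 is a latent ortho-quinone methide. C2-aryl and C3-OH are trans like the ends of an (E)-alkene, and the all-equatorial ring C (2,4-cis, 2,3-trans, 3,4-trans) is the endo adduct.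
4. The quinone methide comes from a diaryl carbinol used as its epimer mixture (stereoconvergent). The carbinol comes from 6-lithio-tetra-O-benzylfisetinidol and 4-benzyloxy-2-hydroxybenzaldehyde; the lower unit and its two stereocentres come from (−)-fisetinidol (chiral pool).
5. Ring order: the lower rings A, C and B are bought intact, the upper rings A and B enter as arenes, and the upper ring C is the only ring made, in the key step.

Key step: step 6

Assumption: (−)-fisetinidol is taken as purchasable from natural-product suppliers.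
Assumption: the catalyst enantiomer that delivers the required face in step 6 is chosen by a model run; both enantiomers are equally available.

**Step 1**
Reactants: 1 (−)-fisetinidol; 2 benzyl bromide
Product: 3 7,3',4'-tri-O-benzylfisetinidol
Conditions: BnBr (3.3 equiv), K2CO3, DMF, rt
Reagents that add atoms: benzyl bromide 2, BrCc1ccccc1
Why: Williamson etherification in which K2CO3 deprotonates only the three phenols, so the secondary 3-OH stays free and no stereocentre is touched.

**Step 2**
Reactants: 3 7,3',4'-tri-O-benzylfisetinidol; 2 benzyl bromide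
Product: 4 3,7,3',4'-tetra-O-benzylfisetinidol
Conditions: NaH, BnBr, Bu4NI (cat.), THF/DMF, 0 °C → rt
Reagents that add atoms: benzyl bromide 2, BrCc1ccccc1
Why: Williamson etherification of the secondary alkoxide, free of C2 epimerisation because all phenols are already capped.

**Step 3**
Reactants: 4 3,7,3',4'-tetra-O-benzylfisetinidol; 5 N-bromosuccinimide
Product: 6 6-bromo-3,7,3',4'-tetra-O-benzylfisetinidol
Conditions: NBS (1.0 equiv), CH2Cl2, −78 → 0 °C, dark
Reagents that add atoms: N-bromosuccinimide 5, O=C1CCC(=O)N1Br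
Why: Electrophilic aromatic bromination at C6, which is para to the ring oxygen and ortho to the 7-benzyloxy group and so the most nucleophilic and least hindered site of the resorcinol-type ring A (C8 lies between two oxygens, ring B is a less activated catechol diether).

**Step 4**
Reactants: 6 6-bromo-3,7,3',4'-tetra-O-benzylfisetinidol; 7 4-(benzyloxy)-2-hydroxybenzaldehyde
Product: 10 [4-(benzyloxy)-2-hydroxyphenyl][tetra-O-benzylfisetinidol-6-yl]methanol (both carbinol epimers), via aryllithium 8 (not isolated), via sodium phenolate 9 (not isolated)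
Conditions: n-BuLi, THF, −78 °C; then 9 (from 7, NaH, THF, 0 °C), −78 → 0 °C; aq. NH4Cl
Reagents that add atoms: n-butyllithium, [Li]CCCC (lithium of 8); sodium hydride, [Na+].[H-] (sodium of 9)
Why: Bromine–lithium exchange followed by 1,2-addition of the aryllithium to the aldehyde, whose phenol is masked as its sodium phenolate so that no aryllithium is lost; the carbinol centre forms as a mixture, which does not matter because step 6 erases it.

**Step 5**
Reactants: 11 1-(benzyloxy)-4-ethynylbenzene; 12 pinacolborane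
Product: 13 (E)-2-{2-[4-(benzyloxy)phenyl]ethenyl}-4,4,5,5-tetramethyl-1,3,2-dioxaborolane
Conditions: HBpin, Cp2Zr(H)Cl (5 mol%), Et3N (cat.), neat, 60 °C
Reagents that add atoms: pinacolborane 12, CC1(C)OBOC1(C)C
Why: Cp2Zr(H)Cl-catalysed syn hydroboration of a terminal alkyne with pinacolborane, which places boron on the terminal carbon and gives the (E)-alkenylboronate.

**Step 6**
Reactants: 10 [4-(benzyloxy)-2-hydroxyphenyl][tetra-O-benzylfisetinidol-6-yl]methanol (both carbinol epimers); 13 (E)-alkenylboronate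
Product: 15 upper-unit C3 pinacolboronate of hexa-O-benzyl guibourtinidol-(4α→6)-fisetinidol (2,3-trans-3,4-trans), via ortho-quinone methide 14 (not isolated)
Conditions: 13 (2 equiv), 3,3'-bis(2,4,6-triisopropylphenyl)-1,1'-binaphthyl-2,2'-diyl N-triflylphosphoramide (10 mol%, using the enantiomer that gives (4S)-15), 5 Å MS, CH2Cl2, −20 °C → rt
Reagents that add atoms: none
Why: Proposed new method: the chiral acid should ionise both carbinol epimers of 10 to the one hydrogen-bonded (E)-ortho-quinone methide 14 (stereoconvergent, the carbinol centre is erased), which should react with the electron-rich (E)-alkenylboronate 13 in an asynchronous inverse-electron-demand oxa-[4+2] cycloaddition, the C3–C4 bond forming ahead of the O1–C2 bond through a p-benzyloxybenzyl-stabilised transition state. The closest known reaction type is the chiral N-triflylphosphoramide- or phosphoric-acid-catalysed [4+2] of ortho-hydroxybenzhydrol-derived ortho-quinone methides with styrenes to 2,4-cis chromans, together with Diels–Alder reactions in which alkenyl pinacolboronates act as the 2π partner with boron retained; the new element is a β-boryl styrene in the hetero version. Ring C is the only ring closed, by [4+2] cycloaddition of O1=C8a–C4a=C4 across C2=C3 (in the stepwise limit a six-membered phenoxide-to-benzylic-cation closure). C4 is set by the catalyst, which shields one face of the methide carbon; C2 is set by the endo orientation of the 4-benzyloxyphenyl group, which places it cis to the outward C4 aryl; C3 is set by suprafacial transfer of the (E)-alkene geometry, which places boron trans to both aryl groups (all-equatorial ring C). The step needs O1-to-C2 regioselectivity, secured by the p-benzyloxyphenyl group on C2 and not opposed by boron on C3; a single quinone methide, secured because only the upper ring A carries a free ortho-OH (the lower 7-OH is benzylated); and retention of boron, secured by the hindered pinacol ester in a non-nucleophilic medium so that ring closure should outrun deborylation.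

**Step 7**
Reactants: 15 upper-unit C3 pinacolboronate; 16 sodium perborate tetrahydrate
Product: 17 hexa-O-benzyl guibourtinidol-(4α→6)-fisetinidol with free upper 3-OH
Conditions: NaBO3·4H2O (5 equiv), THF/H2O 1:1, rt
Reagents that add atoms: sodium perborate tetrahydrate 16, [Na+].[Na+].O[B-]1(O)OO[B-](O)(O)OO1.O.O.O.O.O.O
Why: Oxidation of a secondary alkyl pinacolboronate by 1,2-shift of carbon from boron to oxygen with retention at C3, under mild perborate conditions of the kind used for chroman-3-yl and other β-alkoxy boronates without ring-opening elimination.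

**Step 8**
Reactants: 17 hexa-O-benzyl guibourtinidol-(4α→6)-fisetinidol with free upper 3-OH
Product: 18 guibourtinidol-(4α→6)-fisetinidol (target)
Conditions: H2 (1 atm), Pd(OH)2 on carbon, THF/MeOH 1:1, rt
Reagents that add atoms: none
Why: Hydrogenolysis of the six benzyl ethers, under mild conditions that should leave the cyclic benzylic C2–O1 bonds and the C4–aryl bond intact, as is routine for benzylated proanthocyanidins.

**Compound list**
(CIP descriptors of the upper unit change with the protecting groups and with boron at C3; the spatial arrangement is that of the target throughout.)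

1 | (−)-fisetinidol, (2R,3S)-2-(3,4-dihydroxyphenyl)-3,4-dihydro-2H-chromene-3,7-diol | Oc1ccc2c(c1)O[C@H](c1ccc(O)c(O)c1)[C@@H](O)C2 | starting material
2 | benzyl bromide | BrCc1ccccc1 | starting material
3 | (2R,3S)-7-(benzyloxy)-2-[3,4-bis(benzyloxy)phenyl]-3,4-dihydro-2H-chromen-3-ol | c1ccccc1COc1ccc2c(c1)O[C@H](c1ccc(OCc3ccccc3)c(OCc3ccccc3)c1)[C@@H](O)C2 | intermediate
4 | (2R,3S)-3,7-bis(benzyloxy)-2-[3,4-bis(benzyloxy)phenyl]-3,4-dihydro-2H-chromene | c1ccccc1COc1ccc2c(c1)O[C@H](c1ccc(OCc3ccccc3)c(OCc3ccccc3)c1)[C@@H](OCc1ccccc1)C2 | intermediate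
5 | N-bromosuccinimide | O=C1CCC(=O)N1Br | starting material
6 | (2R,3S)-6-bromo-3,7-bis(benzyloxy)-2-[3,4-bis(benzyloxy)phenyl]-3,4-dihydro-2H-chromene | c1ccccc1COc1c(Br)cc2c(c1)O[C@H](c1ccc(OCc3ccccc3)c(OCc3ccccc3)c1)[C@@H](OCc1ccccc1)C2 | intermediate
7 | 4-(benzyloxy)-2-hydroxybenzaldehyde | O=Cc1ccc(OCc2ccccc2)cc1O | starting material
8 | [(2R,3S)-3,7-bis(benzyloxy)-2-[3,4-bis(benzyloxy)phenyl]-3,4-dihydro-2H-chromen-6-yl]lithium | c1ccccc1COc1c([Li])cc2c(c1)O[C@H](c1ccc(OCc3ccccc3)c(OCc3ccccc3)c1)[C@@H](OCc1ccccc1)C2 | intermediate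
9 | sodium 5-(benzyloxy)-2-formylphenolate | [Na+].[O-]c1cc(OCc2ccccc2)ccc1C=O | intermediate
10 | [4-(benzyloxy)-2-hydroxyphenyl][(2R,3S)-3,7-bis(benzyloxy)-2-[3,4-bis(benzyloxy)phenyl]-3,4-dihydro-2H-chromen-6-yl]methanol, both epimers at the carbinol carbon | c1ccccc1COc1c(C(O)c3ccc(OCc4ccccc4)cc3O)cc2c(c1)O[C@H](c1ccc(OCc3ccccc3)c(OCc3ccccc3)c1)[C@@H](OCc1ccccc1)C2 | intermediate
11 | 1-(benzyloxy)-4-ethynylbenzene | C#Cc1ccc(OCc2ccccc2)cc1 | starting material
12 | pinacolborane (4,4,5,5-tetramethyl-1,3,2-dioxaborolane) | CC1(C)OBOC1(C)C | starting material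
13 | (E)-2-{2-[4-(benzyloxy)phenyl]ethenyl}-4,4,5,5-tetramethyl-1,3,2-dioxaborolane | CC1(C)OB(/C=C/c2ccc(OCc3ccccc3)cc2)OC1(C)C | intermediate
14 | (6E)-3-(benzyloxy)-6-{[(2R,3S)-3,7-bis(benzyloxy)-2-[3,4-bis(benzyloxy)phenyl]-3,4-dihydro-2H-chromen-6-yl]methylidene}cyclohexa-2,4-dien-1-one | O=C1C=C(OCc2ccccc2)C=C/C1=C\c1cc2c(cc1OCc1ccccc1)O[C@H](c1ccc(OCc3ccccc3)c(OCc3ccccc3)c1)[C@@H](OCc1ccccc1)C2 | intermediate
15 | 2-[(2S,3S,4S)-7-(benzyloxy)-2-[4-(benzyloxy)phenyl]-4-[(2R,3S)-3,7-bis(benzyloxy)-2-[3,4-bis(benzyloxy)phenyl]-3,4-dihydro-2H-chromen-6-yl]-3,4-dihydro-2H-chromen-3-yl]-4,4,5,5-tetramethyl-1,3,2-dioxaborolane (2,3-trans-3,4-trans, 4α-aryl) | c1ccccc1COc1ccc([C@H]2Oc3cc(OCc5ccccc5)ccc3[C@@H](c3cc4c(cc3OCc3ccccc3)O[C@H](c3ccc(OCc5ccccc5)c(OCc5ccccc5)c3)[C@@H](OCc3ccccc3)C4)[C@@H]2B2OC(C)(C)C(C)(C)O2)cc1 | intermediate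
16 | sodium perborate tetrahydrate, NaBO3·4H2O (dimeric peroxoborate) | [Na+].[Na+].O[B-]1(O)OO[B-](O)(O)OO1.O.O.O.O.O.O | starting material
17 | (2R,3S,4S)-7-(benzyloxy)-2-[4-(benzyloxy)phenyl]-4-[(2R,3S)-3,7-bis(benzyloxy)-2-[3,4-bis(benzyloxy)phenyl]-3,4-dihydro-2H-chromen-6-yl]-3,4-dihydro-2H-chromen-3-ol (2,3-trans-3,4-trans, 4α-aryl) | c1ccccc1COc1ccc([C@H]2Oc3cc(OCc5ccccc5)ccc3[C@@H](c3cc4c(cc3OCc3ccccc3)O[C@H](c3ccc(OCc5ccccc5)c(OCc5ccccc5)c3)[C@@H](OCc3ccccc3)C4)[C@@H]2O)cc1 | intermediate
18 | (2R,3S,4R)-4-[(2R,3S)-2-(3,4-dihydroxyphenyl)-3,7-dihydroxy-3,4-dihydro-2H-chromen-6-yl]-2-(4-hydroxyphenyl)-3,4-dihydro-2H-chromene-3,7-diol, guibourtinidol-(4α→6)-fisetinidol | Oc1ccc([C@H]2Oc3cc(O)ccc3[C@@H](c3cc4c(cc3O)O[C@H](c3ccc(O)c(O)c3)[C@@H](O)C4)[C@@H]2O)cc1 | target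

**Step count and risks**
Total step count: 8. Longest linear sequence: 7 steps (steps 1, 2, 3, 4, 6, 7, 8); step 5 is a one-step side branch.

Steps most likely to fail:

1. Step 6 (the proposed method). The benzylic cation may lose boron (alkenyl transfer to C4) instead of closing the ring, the catalyst may discriminate the faces of the methide carbon poorly, or the quinone methide may be consumed by Friedel–Crafts self-condensation.
 Fallback, from 10 back to 17, by known reaction types: carbinol 10 and alkyne 11 would be combined under the same chiral N-triflylphosphoramide (whichever enantiomer gives (4S)-F1). This is the known acid-catalysed [4+2] of ortho-quinone methides with terminal arylalkynes, and should give the 2,4-diaryl-4H-chromene F1 (the two C4 epimers are diastereomers and separable if the catalyst control is incomplete). BH3·SMe2 in THF should then add across the C2=C3 enol ether with boron at C3 anti to the C4 aryl and hydrogen syn at C2, as known for flav-2-enes, giving the C3 alkylborane F2, which is not isolated. NaBO3·4H2O would oxidise it to 17 with the 2,3-trans-3,4-trans arrangement.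

2. Step 4. The aryllithium may be quenched by proton transfer before it adds to the deactivated phenolate aldehyde, or the electron-rich carbinol may ionise on work-up and self-condense.
 Fallback, from 4 back to 10 (bypassing bromide 6), with the polarity reversed: Vilsmeier–Haack formylation of 4 (POCl3, DMF) at C6 should give the 6-carbaldehyde F3. 5-(Benzyloxy)-2-bromophenol (Oc1cc(OCc2ccccc2)ccc1Br) with two equivalents of n-BuLi in THF at −78 °C should give lithium 5-(benzyloxy)-2-lithiophenolate F4. F4 would add to the neutral aldehyde F3 and give 10 after NH4Cl work-up.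

3. Step 7. The peroxoborate ate complex may undergo ring-opening β-elimination (the equatorial C3–B bond is antiperiplanar to C2–O1 and the leaving group is a phenoxide) in competition with the 1,2-shift.
 Fallback, from 15 back to 17, through a different boron species and oxidant class: KHF2 in MeOH/H2O should convert 15 into the potassium trifluoroborate F5. F5 would be oxidised with KHSO5 (used as 2KHSO5·KHSO4·K2SO4) in acetone/water at rt within minutes, with retention at C3 and without free hydroxide.

**Further compounds**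
F1 | step 6 | (4S)-7-(benzyloxy)-2-[4-(benzyloxy)phenyl]-4-[(2R,3S)-3,7-bis(benzyloxy)-2-[3,4-bis(benzyloxy)phenyl]-3,4-dihydro-2H-chromen-6-yl]-4H-chromene | c1ccccc1COc1ccc(C2=C[C@H](c3cc4c(cc3OCc3ccccc3)O[C@H](c3ccc(OCc5ccccc5)c(OCc5ccccc5)c3)[C@@H](OCc3ccccc3)C4)c3ccc(OCc5ccccc5)cc3O2)cc1
F2 | step 6 | [(2S,3S,4S)-7-(benzyloxy)-2-[4-(benzyloxy)phenyl]-4-[(2R,3S)-3,7-bis(benzyloxy)-2-[3,4-bis(benzyloxy)phenyl]-3,4-dihydro-2H-chromen-6-yl]-3,4-dihydro-2H-chromen-3-yl]borane (monoalkylborane form) | c1ccccc1COc1ccc([C@H]2Oc3cc(OCc5ccccc5)ccc3[C@@H](c3cc4c(cc3OCc3ccccc3)O[C@H](c3ccc(OCc5ccccc5)c(OCc5ccccc5)c3)[C@@H](OCc3ccccc3)C4)[C@@H]2B)cc1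
F3 | step 4 | (2R,3S)-3,7-bis(benzyloxy)-2-[3,4-bis(benzyloxy)phenyl]-3,4-dihydro-2H-chromene-6-carbaldehyde | c1ccccc1COc1c(C=O)cc2c(c1)O[C@H](c1ccc(OCc3ccccc3)c(OCc3ccccc3)c1)[C@@H](OCc1ccccc1)C2
F4 | step 4 | lithium 5-(benzyloxy)-2-lithiophenolate | [Li+].[O-]c1cc(OCc2ccccc2)ccc1[Li]
F5 | step 7 | potassium trifluoro[(2S,3S,4S)-7-(benzyloxy)-2-[4-(benzyloxy)phenyl]-4-[(2R,3S)-3,7-bis(benzyloxy)-2-[3,4-bis(benzyloxy)phenyl]-3,4-dihydro-2H-chromen-6-yl]-3,4-dihydro-2H-chromen-3-yl]borate | c1ccccc1COc1ccc([C@H]2Oc3cc(OCc5ccccc5)ccc3[C@@H](c3cc4c(cc3OCc3ccccc3)O[C@H](c3ccc(OCc5ccccc5)c(OCc5ccccc5)c3)[C@@H](OCc3ccccc3)C4)[C@@H]2[B-](F)(F)F)cc1.[K+]
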